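In a one-step world the living ends stand at a fixed level in proportion to c(initiator), uptake of free monomer is pseudo-first-order, and the clock runs in proportion to c(initiator).

| setting | midnight | flask |
|---|---|---|
| free monomer | 20 mM (fed, over 10 s) | 20 mM (fed, over 10 s) |
| initiator | 0.40 mM | 0.20 mM |
| remark | run made earlier |  |
| time |  | 25 min |

midnight run (percent of the free monomer charged): time / min: monomer in chains / % = 0.417: 39.9; 1.00: 79.0; 2.00: 77.4; 3.00: 73.5; 5.00: 66.9; 6.00: 65.0; 8.00: 62.1

(scatter of a reading: 0.5 percentage points)

- percentages count the free monomer that a species holds: one self-condensation product or idle adduct counts as two
- monomer in chains is meant together with its idle adduct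
- what may be going on: monomer in chains + initiator <-> isomer of the product + initiator; free monomer + monomer in chains <-> idle adduct; free monomer + living end -> monomer in chains + living end; free monomer + initiator -> living end + monomer in chains; 2 free monomer -> self-condensation product
- in an amount of monomer in chains, one idle adduct counts as one monomer in chains
- no earlier run changes the charge of initiator; that part of a forecast is a guess

- when, up to 25 min, the flask holds most monomer in chains
- the amount of monomer in chains, in percent of the free monomer charged, at that time

The top midnight readings stand at 1.00 min and 2.00 min, and I take their midpoint, 1.50 min, as a rough peak time for that run. In the one-step world this flask, with half the midnight initiator, takes twice as long, so its peak comes at 3.00 min.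

Now I put that answer back in. Living ends are made from initiator while free monomer waits, so if this flask took twice as long, half the rate of making them would give as many ends as at midnight. With as many ends the clock does not stretch, and the peak stays at 1.50 min, which is the other extreme.

I expect the flask between these. At a fixed charge of free monomer, ends grow with c(initiator) times the uptake clock, and that clock shrinks as ends grow, so the clock squared goes as one over c(initiator). This gives the clock stretch, the square root of the ratio of initiator charges, 1.41. Reading the peak on this uptake clock, I put it at 2.12 min. For the height I keep the top midnight reading, 79.0 %, as a guess.

The forecast says 2.6 min (1.8 min to 3.8 min) and 78 % (73 % to 81 %), holding that “Halving the initiator should therefore roughly double the timescale of both growth and isomerisation”.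

The flask gives 82.1 % at 2.02 min, when free monomer stands at 1.53 % and living end at 0.0363 mM. Dividing that time by the stretch gives 1.43 min, which lies between the midnight readings at 1.00 min and 2.00 min.

    monomer in chains + initiator ⇌ isomer of the product + initiator, rate k1*[initiator]*[monomer in chains] forward; the back reaction follows from the equilibrium constant (K = 0.529, k = 6.98 M⁻¹ s⁻¹)
    free monomer + monomer in chains ⇌ idle adduct, settled at all times (K = 20.4 M⁻¹)
    free monomer + living end → monomer in chains + living end, rate k3*[living end]*[free monomer] (k = 1410 M⁻¹ s⁻¹)
    free monomer + initiator → living end + monomer in chains (k = 0.299 M⁻¹ s⁻¹)
    2 free monomer → self-condensation product (k = 0.121 M⁻¹ s⁻¹)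

The neighbour flask has 0.050 mM of initiator, a cut by a factor of 4.00, so the stretch enters two times. Ends go as one over the stretch, so from 0.0367 mM in the flask I expect 0.0184 mM of living end there. The computed value at 25.0 min is 0.0164 mM.

The numbers in the tables were computed for an exercise; the scatter is artificial.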